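**Plan**

1. Cuts (isochromene numbering in each half: C1, O2, C3, C4, C4a, C5, C6, C7, C8, C8a). The bond from the bridge CH2 to C7 of the quinone methide half is cut first. This leaves an ortho-quinone methide of the isochroman half and the monomer decarboxycitrinin, and the isochroman half is the C1 hydride adduct of that same monomer.
2. In the monomer the pyran ring is opened at O2–C1 (C3–OH plus C1 aldehyde). The ring-fusion bond C4a–C8a is then cut, which unrolls the carbocycle to a linear pentaketide chain, and the chain is cut at C4a–C5 and C6–C7.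
3. Enabling feature: along the carbocycle C4a–C5–C6–C7–C8–C8a and its substituent C1, oxygen sits on alternate carbons (C1, C8, C6). C8a is therefore the central carbon of a 1,3-dicarbonyl unit, and the oxygen-free C4a, six atoms on, is the trace of a dehydrated ketone. This is the aldol closure of the polyketide biosynthesis.
4. Forward: two acylations join C6–C7 and C4a–C5, the carbocycle closes with all six substituents in place (step 6), and the pyran ring closes (step 8). Part of the monomer is reduced and aminomethylated, and the halves are joined at the bridge (step 11).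
5. Helpers: a 2,2-dimethyl-1,3-dioxin-4-one ring masks C1 (acid level) and the C8 enol, and a silyl ether keeps O2 off the ketones. They leave in steps 7 and 8.
6. Stereochemistry: C3 comes from methyl (R)-3-hydroxybutanoate and C4 from an anti-selective Fráter–Seebach methylation. The one (3R,4S) pair serves both halves, and the uncontrolled C5 centre of the chain vanishes on aromatisation.

Key step: step 6

Assumption: the quinone methide unit is drawn as the 8-oxo/6-hydroxy tautomer of the given structure; it should equilibrate freely with the 6-oxo/8-hydroxy tautomer and, in wet media, with its C1 hydrate, so no step has to control this and drying restores the quinone methide.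

**Route**

Step 1
Reactants: 1 methyl (R)-3-hydroxybutanoate
Product: 2 methyl (2R,3R)-3-hydroxy-2-methylbutanoate
Conditions: LiN(iPr)2 (2.2 equiv), THF, −78 to −20 °C; MeI, DMPU, −78 to 0 °C
Reagents that add atoms: iodomethane, CI
Why: Fráter–Seebach alkylation, in which the chelated lithium alkoxide enolate should be methylated on the face opposite the carbinol methyl group, so that C3 controls the new centre (later C4) and the anti (2R,3R) ester results.

Step 2
Reactants: 2 methyl (2R,3R)-3-hydroxy-2-methylbutanoate
Product: 3 methyl (2R,3R)-3-(tert-butyldimethylsilyloxy)-2-methylbutanoate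
Conditions: TBSCl, imidazole, DMF, 23 °C
Reagents that add atoms: tert-butyldimethylsilyl chloride, CC(C)(C)[Si](C)(C)Cl
Why: Standard silylation of a secondary alcohol; the silyl ether later keeps O2 from adding to the C6 ketone of the polycarbonyl chain.

Step 3
Reactants: 3 methyl (2R,3R)-3-(tert-butyldimethylsilyloxy)-2-methylbutanoate
Product: 4 (2R,3R)-3-(tert-butyldimethylsilyloxy)-N-methoxy-N,2-dimethylbutanamide
Conditions: MeNH(OMe)·HCl, iPrMgCl, THF, −20 to 0 °C
Reagents that add atoms: N,O-dimethylhydroxylamine hydrochloride, CNOC.Cl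
Why: Weinreb amide formation by direct aminolysis of the ester with the magnesium amide, a protocol that is known to leave the α-stereocentre of β-silyloxy esters intact.

Step 4
Reactants: 5 2,2,6-trimethyl-4H-1,3-dioxin-4-one; 6 propanoyl chloride
Product: 7 2,2-dimethyl-6-(2-oxobutyl)-4H-1,3-dioxin-4-one
Conditions: LiN(SiMe3)2 (2 equiv), THF, −78 °C; then 6, −78 °C
Reagents that add atoms: none
Why: γ-Acylation of the lithium dienolate of the dioxinone with an acid chloride, the standard entry to 6-(2-oxoalkyl)dioxinones, with the second equivalent of base taking up the more acidic product.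

Step 5
Reactants: 7 2,2-dimethyl-6-(2-oxobutyl)-4H-1,3-dioxin-4-one; 4 (2R,3R)-3-(tert-butyldimethylsilyloxy)-N-methoxy-N,2-dimethylbutanamide
Product: 8 6-[(5R,6R)-6-(tert-butyldimethylsilyloxy)-3,5-dimethyl-2,4-dioxoheptyl]-2,2-dimethyl-4H-1,3-dioxin-4-one (C5 epimers and enol forms)
Conditions: 7, LiN(iPr)2 (2.1 equiv), THF, −78 to −30 °C; then 4, −78 to −10 °C
Reagents that add atoms: none
Why: Crossed Claisen-type acylation of a 1,3-dicarbonyl dianion, in which the second-formed, more basic carbanion at C5 reacts and the chelated tetrahedral adduct of the Weinreb amide holds until work-up, so that over-addition and epimerisation at C4 should be avoided and the new C5 centre needs no control.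

Step 6
Reactants: 8 6-[(5R,6R)-6-(tert-butyldimethylsilyloxy)-3,5-dimethyl-2,4-dioxoheptyl]-2,2-dimethyl-4H-1,3-dioxin-4-one
Product: 10 5-[(2S,3R)-3-(tert-butyldimethylsilyloxy)butan-2-yl]-7-hydroxy-2,2,6-trimethyl-4H-1,3-benzodioxin-4-one, via aldol adduct 9 (not isolated)
Conditions: Et3N, CH2Cl2, 23 to 40 °C
Reagents that add atoms: none
Why: Et3N removes a C7 proton (flanked by the C6 ketone and the dioxinone), the extended dienolate attacks the C4a ketone through its α-carbon C8a (C5 of the dioxinone) to give 9, and E1cB loss of water followed by enolisation of the C6 ketone gives the phenol. The closest known reaction type is the amine- or carbonate-induced aromatisation of 6-(2,4-dioxoalkyl)-1,3-dioxin-4-ones to acetonide-protected resorcylates, which copies the aldol cyclisation of a polyketide synthase. One ring closes, the carbocycle C4a–C5–C6–C7–C8–C8a, in the 6-(enolexo)-exo-trig mode. No lasting stereocentre is made, since the centres at C4a, C5 and C8a of 9 are erased on aromatisation, so all C5 epimers and enol forms of 8 converge on one product, while C3 and C4 stay untouched because the far more acidic C5 and C7 protons buffer the weak base. The step needs C8a-to-C4a aldol closure in preference to Claisen closure (C5 to C1), O-cyclisation to a pyranone and β-elimination of silanolate; the dioxinone holds C1 trans to the chain across C8=C8a and out of reach, masks C8 as an enol ether and leaves C4a as the only ketone six atoms from a nucleophilic carbon, and the silyl ether blocks attack of O2 on C6.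

Step 7
Reactants: 10 5-[(2S,3R)-3-(tert-butyldimethylsilyloxy)butan-2-yl]-7-hydroxy-2,2,6-trimethyl-4H-1,3-benzodioxin-4-one
Product: 11 2-[(2S,3R)-3-(tert-butyldimethylsilyloxy)butan-2-yl]-4,6-dihydroxy-3-methylbenzaldehyde
Conditions: iBu2AlH (3.5 equiv), CH2Cl2, −78 °C; then H2O
Reagents that add atoms: none
Why: Known partial reduction of 2,2-dimethyl-1,3-benzodioxin-4-ones to salicylaldehydes, in which the first equivalent is consumed by the phenol, the aluminium hemiacetal persists at −78 °C, and it collapses only on work-up with loss of acetone, which removes the temporary ring and brings C1 to the aldehyde level.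

Step 8
Reactants: 11 2-[(2S,3R)-3-(tert-butyldimethylsilyloxy)butan-2-yl]-4,6-dihydroxy-3-methylbenzaldehyde
Product: 14 decarboxycitrinin (3R,4S)-6-hydroxy-3,4,5-trimethyl-3,4-dihydroisochromen-8-one, via hydroxy aldehyde 12 (not isolated), via lactol 13 (not isolated)
Conditions: 48% aq. HF, MeCN, 0 to 23 °C; toluene azeotrope
Reagents that add atoms: none
Why: Fluoride-mediated desilylation frees the C3 hydroxyl, which adds to the ortho formyl group (6-exo-trig), and acid-promoted loss of water from the lactol gives the quinone methide as a stabilised vinylogous acid, the same closure that ends the classical routes to citrinin and that touches neither stereocentre.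

Step 9
Reactants: 14 decarboxycitrinin (a portion of the material)
Product: 15 (3R,4S)-3,4,5-trimethylisochroman-6,8-diol
Conditions: NaBH4, MeOH, 0 °C
Reagents that add atoms: none
Why: Conjugate hydride addition to the electrophilic C1 terminus of the quinone methide with rearomatisation, the reaction type by which citrinin is converted into dihydrocitrinin.

Step 10
Reactants: 15 (3R,4S)-3,4,5-trimethylisochroman-6,8-diol
Product: 16 (3R,4S)-7-[(dimethylamino)methyl]-3,4,5-trimethylisochroman-6,8-diol
Conditions: 37% aq. CH2O, 40% aq. Me2NH (premixed, excess), EtOH, 0 to 23 °C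
Reagents that add atoms: formaldehyde, C=O; dimethylamine, CNC
Why: Mannich reaction of a resorcinol, whose regiochemistry is fixed because C7, between the two hydroxyl groups, is the only unsubstituted ring position.

Step 11
Reactants: 16 (3R,4S)-7-[(dimethylamino)methyl]-3,4,5-trimethylisochroman-6,8-diol; 14 decarboxycitrinin
Product: 18 dicitrinone I, via ortho-quinone methide 17 (not isolated)
Conditions: 1,4-dioxane, 100 °C, slow N2 stream
Reagents that add atoms: none
Why: Thermal loss of Me2NH from the ortho-hydroxybenzylamine gives 17, which should be captured in a Michael addition by C7 of 14, the α-carbon of its enolised 1,3-dicarbonyl unit and its only nucleophilic C–H site, a known way to unsymmetrical methylene-bridged phenol/1,3-dicarbonyl dimers that also copies the presumed biosynthetic union.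

**Compound list**

1 | methyl (R)-3-hydroxybutanoate | C[C@@H](O)CC(=O)OC | starting material
2 | methyl (2R,3R)-3-hydroxy-2-methylbutanoate | COC(=O)[C@H](C)[C@@H](C)O | intermediate
3 | methyl (2R,3R)-3-(tert-butyldimethylsilyloxy)-2-methylbutanoate | COC(=O)[C@H](C)[C@@H](C)O[Si](C)(C)C(C)(C)C | intermediate
4 | (2R,3R)-3-(tert-butyldimethylsilyloxy)-N-methoxy-N,2-dimethylbutanamide | CON(C)C(=O)[C@H](C)[C@@H](C)O[Si](C)(C)C(C)(C)C | intermediate
5 | 2,2,6-trimethyl-4H-1,3-dioxin-4-one | CC1=CC(=O)OC(C)(C)O1 | starting material
6 | propanoyl chloride | CCC(=O)Cl | starting material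
7 | 2,2-dimethyl-6-(2-oxobutyl)-4H-1,3-dioxin-4-one | CCC(=O)CC1=CC(=O)OC(C)(C)O1 | intermediate
8 | 6-[(5R,6R)-6-(tert-butyldimethylsilyloxy)-3,5-dimethyl-2,4-dioxoheptyl]-2,2-dimethyl-4H-1,3-dioxin-4-one (C5 unfixed) | CC(C(=O)CC1=CC(=O)OC(C)(C)O1)C(=O)[C@H](C)[C@@H](C)O[Si](C)(C)C(C)(C)C | intermediate
9 | aldol adduct: 5-[(2R,3R)-3-(tert-butyldimethylsilyloxy)butan-2-yl]-5-hydroxy-2,2,6-trimethyl-4a,5-dihydro-4H-1,3-benzodioxine-4,7(6H)-dione (new centres unfixed) | CC1C(=O)C=C2OC(C)(C)OC(=O)C2C1(O)[C@H](C)[C@@H](C)O[Si](C)(C)C(C)(C)C | intermediate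
10 | 5-[(2S,3R)-3-(tert-butyldimethylsilyloxy)butan-2-yl]-7-hydroxy-2,2,6-trimethyl-4H-1,3-benzodioxin-4-one | Cc1c(O)cc2OC(C)(C)OC(=O)c2c1[C@H](C)[C@@H](C)O[Si](C)(C)C(C)(C)C | intermediate
11 | 2-[(2S,3R)-3-(tert-butyldimethylsilyloxy)butan-2-yl]-4,6-dihydroxy-3-methylbenzaldehyde | Cc1c(O)cc(O)c(C=O)c1[C@H](C)[C@@H](C)O[Si](C)(C)C(C)(C)C | intermediate
12 | 4,6-dihydroxy-2-[(2S,3R)-3-hydroxybutan-2-yl]-3-methylbenzaldehyde | Cc1c(O)cc(O)c(C=O)c1[C@H](C)[C@@H](C)O | intermediate
13 | (3R,4S)-3,4,5-trimethylisochroman-1,6,8-triol (lactol, C1 unfixed) | Cc1c(O)cc(O)c2c1[C@H](C)[C@@H](C)OC2O | intermediate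
14 | decarboxycitrinin, (3R,4S)-6-hydroxy-3,4,5-trimethyl-3,4-dihydroisochromen-8-one | CC1=C2C(=CO[C@H](C)[C@H]2C)C(=O)C=C1O | intermediate
15 | (3R,4S)-3,4,5-trimethylisochroman-6,8-diol | Cc1c(O)cc(O)c2c1[C@H](C)[C@@H](C)OC2 | intermediate
16 | (3R,4S)-7-[(dimethylamino)methyl]-3,4,5-trimethylisochroman-6,8-diol | Cc1c(O)c(CN(C)C)c(O)c2c1[C@H](C)[C@@H](C)OC2 | intermediate
17 | (3R,4S)-8-hydroxy-3,4,5-trimethyl-7-methylidene-3,4-dihydro-1H-isochromen-6(7H)-one | C=C1C(=O)C(C)=C2C(=C1O)CO[C@H](C)[C@H]2C | intermediate
18 | dicitrinone I | CC1=C2C(=CO[C@H](C)[C@H]2C)C(=O)C(Cc2c(O)c(C)c3c(c2O)CO[C@H](C)[C@H]3C)=C1O | target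

**Count**

Total steps: 11. Longest linear sequence: 10 steps (steps 1, 2, 3, 5, 6, 7, 8, 9, 10, 11). Step 4 is a one-step side branch from commercial 5 and 6.

**The three steps most likely to fail**

Step 5.
- What may go wrong: the secondary C5 carbanion adds only slowly to the α-branched amide. Proton transfer from the α-position of 4 and β-elimination of silanolate could then take over.
- Fallback: aldol addition and oxidation in place of acylation, setting out from 3.
- iBu2AlH in CH2Cl2 at −78 °C should reduce 3 to (2R,3R)-3-(tert-butyldimethylsilyloxy)-2-methylbutanal F1.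
- The dianion of 7 should add through C5 to this more electrophilic and less crowded carbonyl group. This gives the C4a carbinol of 8 (β-hydroxy ketone, epimers at C4a and C5) F2.
- Dess–Martin oxidation of the carbinol comes back to the route at 8.

Step 6.
- What may go wrong: aldol closure is sluggish at a ketone flanked by two tertiary carbons. O-cyclisation or retro-Claisen cleavage of the chain could then compete.
- Fallback: ketene generation and trapping, then closure of an open-chain β-keto ester, setting out from 8.
- Heating 8 with methanol in toluene at 110 °C should expel acetone in a retro-hetero-Diels–Alder reaction and give the acylketene F3.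
- Methanol traps F3 as methyl (8R,9R)-9-(tert-butyldimethylsilyloxy)-6,8-dimethyl-3,5,7-trioxodecanoate F4. Its C8a is a free β-keto ester methylene, more acidic and less encumbered than the dioxinone CH.
- Cs2CO3 in MeOH followed by acidification should close and dehydrate F4 to methyl 2-[(2S,3R)-3-(tert-butyldimethylsilyloxy)butan-2-yl]-4,6-dihydroxy-3-methylbenzoate F5.
- Aq. HF in MeCN removes the silyl group, and the freed alcohol lactonises to (3R,4S)-6,8-dihydroxy-3,4,5-trimethylisochroman-1-one F6.
- Excess iBu2AlH at −78 °C, with the phenols carried as aluminium phenoxides, should reduce F6 to lactol 13. Loss of water on acidic work-up comes back to the route at 14.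

Step 11.
- What may go wrong: the liberated amine adds reversibly to C1 of the quinone methide and opens the pyran ring. Self-condensation of the transient ortho-quinone methide and thermal decay of 14 are further risks.
- Fallback: the bridge is made on the robust aromatic aldehyde and the quinone methide is formed last, setting out from 16 and 11.
- Heating 16 and 11 in 1,4-dioxane should let the phenoxide of 11 take up 17 at its free position between the two hydroxyl groups. This gives 2-[(2S,3R)-3-(tert-butyldimethylsilyloxy)butan-2-yl]-5-{[(3R,4S)-6,8-dihydroxy-3,4,5-trimethylisochroman-7-yl]methyl}-4,6-dihydroxy-3-methylbenzaldehyde F7.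
- Aq. HF in MeCN then removes the silyl group and closes the pyran ring as in step 8, which comes back to the route at 18.

**Further compounds**

F1 | step 5 | (2R,3R)-3-(tert-butyldimethylsilyloxy)-2-methylbutanal | O=C[C@H](C)[C@@H](C)O[Si](C)(C)C(C)(C)C
F2 | step 5 | C4a carbinol of 8 (β-hydroxy ketone, epimers at C4a and C5) | CC(C(=O)CC1=CC(=O)OC(C)(C)O1)C(O)[C@H](C)[C@@H](C)O[Si](C)(C)C(C)(C)C
F3 | step 6 | acylketene from 8 by loss of acetone | CC(C(=O)CC(=O)C=C=O)C(=O)[C@H](C)[C@@H](C)O[Si](C)(C)C(C)(C)C
F4 | step 6 | methyl (8R,9R)-9-(tert-butyldimethylsilyloxy)-6,8-dimethyl-3,5,7-trioxodecanoate | COC(=O)CC(=O)CC(=O)C(C)C(=O)[C@H](C)[C@@H](C)O[Si](C)(C)C(C)(C)C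
F5 | step 6 | methyl 2-[(2S,3R)-3-(tert-butyldimethylsilyloxy)butan-2-yl]-4,6-dihydroxy-3-methylbenzoate | COC(=O)c1c(O)cc(O)c(C)c1[C@H](C)[C@@H](C)O[Si](C)(C)C(C)(C)C
F6 | step 6 | (3R,4S)-6,8-dihydroxy-3,4,5-trimethylisochroman-1-one | Cc1c(O)cc(O)c2c1[C@H](C)[C@@H](C)OC2=O
F7 | step 11 | 2-[(2S,3R)-3-(tert-butyldimethylsilyloxy)butan-2-yl]-5-{[(3R,4S)-6,8-dihydroxy-3,4,5-trimethylisochroman-7-yl]methyl}-4,6-dihydroxy-3-methylbenzaldehyde | Cc1c(O)c(Cc2c(O)c(C)c3c(c2O)CO[C@H](C)[C@H]3C)c(O)c(C=O)c1[C@H](C)[C@@H](C)O[Si](C)(C)C(C)(C)C
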